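**Assumption:** the SMILES is taken as the definition of the target, i.e. the CHPh ring carbon lies between the aroyl‑bearing and the prenyl‑bearing carbons (Ph cis to prenyl, trans to the aroyl group). The route has not been run; selectivities are predicted from precedent and models.

## Retrosynthetic overview

1. Target ⇐ MOM removal ⇐ aryl ketone from lithiated tris‑MOM‑phloroglucinol and a cyclohexene methyl ester.
2. Prenyl group and final alkene position ⇐ Cope [3,3] shift of a ring 1,1‑dimethylallyl group; it is suprafacial, so prenyl lands cis to Ph.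
3. The only ring formed, the cyclohexene ⇐ endo Diels–Alder of a 1‑phenyl diene with a vinyl ketone; Ph on the diene terminus puts the acyl carbon next to CHPh.
4. Absolute configuration ⇐ the bought carbinol of hexahydromandelic acid in the dienophile; it is then cut out, its carboxyl carbon staying as the ester (later ketone) carbon.
5. Diene ⇐ prenyl Grignard γ‑addition to 3‑ethoxymethacrolein, then Horner–Wadsworth–Emmons.

## Route

**Step 1**
Reactants: 1 prenylmagnesium chloride; 2 (E)‑3‑ethoxy‑2‑methylprop‑2‑enal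
Product: 3 (2E)‑2,4,4‑trimethylhexa‑2,5‑dienal
Conditions: THF, −78 → 0 °C; then 2 M HCl, rt
Reagents that add atoms: prenylmagnesium chloride, CC(C)=CC[Mg]Cl; water (aldehyde O), O
Why: The allylic Grignard adds 1,2 to the aldehyde through its γ‑carbon (SE2′), creating the quaternary 1,1‑dimethylallyl carbon, and acid hydrolysis of the β‑alkoxy allylic alcohol transposes it to the (E)‑enal; no stereocentre.

**Step 2**
Reactants: 3; 4 diethyl benzylphosphonate
Product: 5 [(1E,3E)‑3,5,5‑trimethylhepta‑1,3,6‑trien‑1‑yl]benzene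
Conditions: NaH, THF, 0 °C → rt
Reagents that add atoms: diethyl benzylphosphonate (PhCH=), CCOP(=O)(Cc1ccccc1)OCC
Why: Horner–Wadsworth–Emmons olefination of an enal with a benzylphosphonate anion gives the (E)‑styryl alkene, and the existing (E)‑trisubstituted alkene is untouched.

**Step 3**
Reactants: 6 hexahydromandelic acid of the appropriate handedness for step 5 (commercial; ring‑hydrogenated mandelic acid); 7 N,O‑dimethylhydroxylamine hydrochloride
Product: 8 2‑cyclohexyl‑2‑hydroxy‑N‑methoxy‑N‑methylacetamide
Conditions: EDC·HCl, HOBt, i‑Pr2NEt, CH2Cl2, 0 °C → rt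
Reagents that add atoms: N,O‑dimethylhydroxylamine, CNOC
Why: Carbodiimide amide coupling to the Weinreb amide; the bought carbinol stereocentre is not involved.

**Step 4**
Reactants: 8; 9 vinylmagnesium bromide
Product: 10 1‑cyclohexyl‑1‑hydroxybut‑3‑en‑2‑one
Conditions: vinylMgBr (3 equiv), THF, −20 → 0 °C; inverse quench into cold 1 M HCl
Reagents that add atoms: vinylmagnesium bromide, C=C[Mg]Br
Why: Weinreb ketone synthesis; the chelated tetrahedral intermediate stops over‑addition and the alkoxide protects the α‑stereocentre, while the acidic inverse quench avoids aza‑Michael addition to the enone.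

**Step 5**
Reactants: 5; 10
Product: 11 2‑cyclohexyl‑2‑hydroxy‑1‑[(1S,2R,5R)‑4‑methyl‑5‑(2‑methylbut‑3‑en‑2‑yl)‑2‑phenylcyclohex‑3‑en‑1‑yl]ethan‑1‑one
Conditions: ZnCl2 (1.1 equiv), CH2Cl2, −45 → −20 °C; purify to one diastereomer
Reagents that add atoms: none (5 and 10 only)
Why: Diels–Alder cycloaddition in which Ph at C1 and Me at C3 of the diene both direct the acyl carbon onto CHPh, endo addition to the (E,E)‑diene places acyl, Ph and dimethylallyl all cis, and the Zn‑chelated s‑cis ketol is attacked anti to cyclohexyl (Masamune model), its handedness being chosen to set C2(R) and C5(R). Because the carbinol is still present, minor facial or exo isomers are diastereomers and are removed here.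

**Step 6**
Reactants: 11
Product: 12 methyl (1R,2R,5R)‑4‑methyl‑5‑(2‑methylbut‑3‑en‑2‑yl)‑2‑phenylcyclohex‑3‑ene‑1‑carboxylate
Conditions: Pb(OAc)4, MeOH/CH2Cl2, 0 °C; then NaOMe, MeOH, 50 °C
Reagents that add atoms: methanol (OCH3), CO
Why: Lead tetraacetate cleavage of the α‑hydroxy ketone (via its methanol hemiketal) removes the carbinol carbon as cyclohexanecarbaldehyde and leaves the methyl ester, and methoxide then epimerises C1 to the more stable trans (ester/Ph diequatorial) isomer without touching C2 or C5.

**Step 7**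
Reactants: 12
Product: 13 methyl (1R,5S,6R)‑4‑methyl‑5‑(3‑methylbut‑2‑en‑1‑yl)‑6‑phenylcyclohex‑3‑ene‑1‑carboxylate
Conditions: 1,2‑dichlorobenzene (degassed, BHT), 200 °C, sealed tube
Reagents that add atoms: none
Why: Cope [3,3] rearrangement: the pseudoaxial 1,1‑dimethylallyl group migrates suprafacially across the ring allyl unit, so prenyl appears on the face it left (cis to Ph) and the ring alkene moves next to the methyl‑bearing carbon; it is driven by loss of the quaternary carbon and gain of a trisubstituted alkene.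

**Step 8**
Reactants: 14 phloroglucinol; 15 chloromethyl methyl ether
Product: 16 1,3,5‑tris(methoxymethoxy)benzene
Conditions: NaH, DMF, 0 °C → rt
Reagents that add atoms: MOMCl, COCCl
Why: Williamson O‑alkylation; MOM groups protect the phenols and direct the later lithiation.

**Step 9**
Reactants: 16; 13
Product: 17 [(1R,5S,6R)‑4‑methyl‑5‑(3‑methylbut‑2‑en‑1‑yl)‑6‑phenylcyclohex‑3‑en‑1‑yl][2,4,6‑tris(methoxymethoxy)phenyl]methanone
Conditions: n‑BuLi, THF, 0 °C; then 13, −78 → 0 °C
Reagents that add atoms: none beyond 16 (n‑BuLi adds nothing)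
Why: Directed ortho‑lithiation between two OMOM groups, then acyl substitution on the ester; the di‑ortho‑substituted ketone is too hindered for a second addition, and C1 stays as the thermodynamic trans epimer.

**Step 10**
Reactants: 17
Product: 18 (2,4,6‑trihydroxyphenyl)[(1R,5S,6R)‑4‑methyl‑5‑(3‑methylbut‑2‑en‑1‑yl)‑6‑phenylcyclohex‑3‑en‑1‑yl]methanone (target)
Conditions: 3 M HCl, MeOH, 40 °C
Reagents that add atoms: none
Why: Acetal hydrolysis removes the three MOM groups under conditions mild enough for the prenyl and ring alkenes; no stereocentre is touched.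

## Compound list

1 | prenylmagnesium chloride | CC(C)=CC[Mg]Cl | starting material
2 | (E)‑3‑ethoxy‑2‑methylprop‑2‑enal | CCO/C=C(\C)C=O | starting material
3 | (2E)‑2,4,4‑trimethylhexa‑2,5‑dienal | C=CC(C)(C)/C=C(\C)C=O | intermediate
4 | diethyl benzylphosphonate | CCOP(=O)(Cc1ccccc1)OCC | starting material
5 | [(1E,3E)‑3,5,5‑trimethylhepta‑1,3,6‑trien‑1‑yl]benzene | C=CC(C)(C)/C=C(C)/C=C/c1ccccc1 | intermediate
6 | hexahydromandelic acid (one enantiomer; carbinol configuration not encoded in the SMILES of 6, 8, 10 and 11) | OC(=O)C(O)C1CCCCC1 | starting material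
7 | N,O‑dimethylhydroxylamine hydrochloride | CNOC.Cl | starting material
8 | 2‑cyclohexyl‑2‑hydroxy‑N‑methoxy‑N‑methylacetamide | CON(C)C(=O)C(O)C1CCCCC1 | intermediate
9 | vinylmagnesium bromide | C=C[Mg]Br | starting material
10 | 1‑cyclohexyl‑1‑hydroxybut‑3‑en‑2‑one | C=CC(=O)C(O)C1CCCCC1 | intermediate
11 | 2‑cyclohexyl‑2‑hydroxy‑1‑[(1S,2R,5R)‑4‑methyl‑5‑(2‑methylbut‑3‑en‑2‑yl)‑2‑phenylcyclohex‑3‑en‑1‑yl]ethan‑1‑one | O=C(C(O)C1CCCCC1)[C@H]1C[C@@H](C(C)(C)C=C)C(C)=C[C@H]1c1ccccc1 | intermediate
12 | methyl (1R,2R,5R)‑4‑methyl‑5‑(2‑methylbut‑3‑en‑2‑yl)‑2‑phenylcyclohex‑3‑ene‑1‑carboxylate | COC(=O)[C@@H]1C[C@@H](C(C)(C)C=C)C(C)=C[C@H]1c1ccccc1 | intermediate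
13 | methyl (1R,5S,6R)‑4‑methyl‑5‑(3‑methylbut‑2‑en‑1‑yl)‑6‑phenylcyclohex‑3‑ene‑1‑carboxylate | CC(C)=CC[C@@H]1C(C)=CC[C@@H](C(=O)OC)[C@@H]1c1ccccc1 | intermediate
14 | phloroglucinol | Oc1cc(O)cc(O)c1 | starting material
15 | chloromethyl methyl ether | COCCl | starting material
16 | 1,3,5‑tris(methoxymethoxy)benzene | COCOc1cc(OCOC)cc(OCOC)c1 | intermediate
17 | [(1R,5S,6R)‑4‑methyl‑5‑(3‑methylbut‑2‑en‑1‑yl)‑6‑phenylcyclohex‑3‑en‑1‑yl][2,4,6‑tris(methoxymethoxy)phenyl]methanone | CC(C)=CC[C@@H]1C(C)=CC[C@@H](C(=O)c2c(OCOC)cc(OCOC)cc2OCOC)[C@@H]1c1ccccc1 | intermediate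
18 | (2,4,6‑trihydroxyphenyl)[(1R,5S,6R)‑4‑methyl‑5‑(3‑methylbut‑2‑en‑1‑yl)‑6‑phenylcyclohex‑3‑en‑1‑yl]methanone | CC(C)=CC[C@@H]1C(C)=CC[C@@H](C(=O)c2c(O)cc(O)cc2O)[C@@H]1c1ccccc1 | target

## Summary

**Total steps:** 10. **Longest linear sequence:** 7 (steps 1, 2, 5, 6, 7, 9, 10).

**Steps most likely to fail, with fallbacks**

1. **Step 5 (Diels–Alder).** The diene terminus carrying the quaternary group is hindered, and the vinyl ketol may polymerise or give lower facial or endo selectivity than the model predicts. Fallback: carry the bought stereocentre as the TiCl4‑chelated acrylate of ethyl (R)‑lactate, react it with diene 5, and treat the adduct with NaOMe/MeOH to reach 12 directly.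
2. **Step 7 (Cope shift at 200 °C).** The rearrangement in a simple cyclohexene may be slow or accompanied by decomposition. Fallback: drop the Cope and build the ring from the 2‑silyloxy diene PhCH=C(prenyl)–C(OTBS)=CH2 with the appropriate enantiomer of the same dienophile. Kinetic protonation of the enol ether sets prenyl cis to Ph, and a regioselective enol triflate followed by Fe‑catalysed MeMgBr coupling installs the methyl‑bearing alkene.
3. **Step 9 (hindered ArLi plus ester).** Enolisation or incomplete addition is possible. Fallback: DIBAL reduction of 13 to the aldehyde, addition of the same aryllithium, and Dess–Martin oxidation of the carbinol to ketone 17.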